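**Retrosynthetic overview**

1. Numbering: C1 lactone C=O, C2=C3, C4 (Me), C5 (OH), C6=C7 (Me), oxazole, C8–C9, C10 (Me), C11, C12 (OMe), tetrahydrofuran C13–C16 plus ring O (C14–O–C1, C15–Br, C16 quaternary), C17, C18=C19 (Z), C20, C21 (Me, OH), C22 acid.
2. The 18-membered lactone (last ring) is opened at C2=C3 (intramolecular Horner–Wadsworth–Emmons reaction of a C14 phosphonoacetate) and at C4–C5 (Evans syn-aldol). The Z-C18=C19 alkene comes from Z-selective cross-metathesis with a lactate-derived C19–C22 ester, and C16–C17 from allylation of a C16 oxocarbenium ion.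
3. Key disconnection: the bromotetrahydrofuran is made by a one-pot (3+2) annulation of the C13 aldehyde (C13=O, the future ring O) with a C14–C16 homoenolate, a titanated γ-alkoxy-α-methylallyl carbamate. Homoaldol addition makes C13–C14; NBS then makes ring O–C16 and places Br on C15.
4. Enabling feature: in the ring O–C13–C14–C15–C16 the oxygen-bearing carbons C14 and C16 are 1,3-related, and C16 (quaternary, bonded to the ring O) is a ketone carbon once C17 is removed. C14–C15–C16 is therefore a β-oxygenated ketone homoenolate, O=C13 an aldehyde, and the C15 bromine the electrophile that turns the intermediate enol carbamate into the ring.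
5. Aldehyde 13 (C8–C13, oxazole, C5–C7 as a Weinreb enamide) derives from (S)-citronellal (C10 methyl; oxazole C2 from the cleaved alkene carbon), with C12 set by catalytic asymmetric alkenylzinc addition. Ring order: oxazole, tetrahydrofuran, macrolactone.

Key step: step 11

Remark 1: atom numbers are those of the overview; CIP descriptors of intermediates can differ from those of the same centre in the target although the spatial arrangement (see SMILES) is unchanged.
Remark 2 (assumption): lithium–titanium exchange on 18 is taken to proceed with inversion, as for other secondary allyl carbamates; this fixes the choice of (R)-17.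

**Step 1**
Reactants: 1 (S)-citronellal
Product: 2 (6S,8S,9E)-2,6-dimethyltetradeca-2,9-dien-8-ol
Conditions: 1-hexyne, Cy2BH, toluene, 0 °C to rt; Me2Zn, −78 °C; (+)-MIB (4 mol%), then 1, −10 °C; aq. NH4Cl
Reagents that add atoms: 1-hexyne, C#CCCCC
Why: Oppolzer–Walsh catalytic asymmetric alkenylzinc addition; the (E)-hexenylzinc species from hydroboration and boron-to-zinc exchange is delivered under ligand control to the Re face of the aldehyde, which sets C12 (8S in 2) independently of the remote C10 methyl group.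

**Step 2**
Reactants: 2 (6S,8S,9E)-2,6-dimethyltetradeca-2,9-dien-8-ol
Product: 3 (6S,8S,9E)-8-methoxy-2,6-dimethyltetradeca-2,9-diene
Conditions: NaH, MeI, THF, 0 °C to rt
Reagents that add atoms: iodomethane, CI
Why: Williamson ether synthesis on the sodium alkoxide; no stereocentre is touched.

**Step 3**
Reactants: 3 (6S,8S,9E)-8-methoxy-2,6-dimethyltetradeca-2,9-diene
Product: 5 (4S,6S,7E)-6-methoxy-4-methyldodec-7-enal, via trisubstituted epoxide 4 (not isolated)
Conditions: mCPBA, CH2Cl2, 0 °C; then H5IO6, THF/H2O, 0 °C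
Reagents that add atoms: mCPBA, OOC(=O)c1cccc(Cl)c1
Why: Prilezhaev epoxidation should pick the electron-rich trisubstituted alkene over the disubstituted alkene deactivated by its allylic methoxy group, and periodic acid then cleaves the epoxide (through the diol) to the aldehyde; no stereocentre is touched.

**Step 4**
Reactants: 5 (4S,6S,7E)-6-methoxy-4-methyldodec-7-enal; 6 L-serine methyl ester hydrochloride
Product: 9 methyl 2-[(3S,5S,6E)-5-methoxy-3-methylundec-6-en-1-yl]oxazole-4-carboxylate, via oxazolidine 7 (not isolated), via oxazoline 8 (not isolated)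
Conditions: K2CO3, N,N-dimethylacetamide, rt; then BrCCl3, DBU, 0 °C to rt
Reagents that add atoms: none
Why: one-pot oxazole synthesis from an aldehyde, i.e. condensation to the oxazolidine followed by two BrCCl3/DBU dehydrogenations (Williams–Wipf-type oxidation) driven by aromatisation; the serine stereocentre is destroyed and the chain stereocentres are remote.

**Step 5**
Reactants: 9 methyl 2-[(3S,5S,6E)-5-methoxy-3-methylundec-6-en-1-yl]oxazole-4-carboxylate
Product: 11 1-{2-[(3S,5S,6E)-5-methoxy-3-methylundec-6-en-1-yl]oxazol-4-yl}ethan-1-one, via Weinreb amide 10 (not isolated)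
Conditions: MeNH(OMe)·HCl, iPrMgCl, THF, −20 °C; then MeMgBr, 0 °C; aq. NH4Cl
Reagents that add atoms: methylmagnesium bromide, C[Mg]Br
Why: telescoped Weinreb ketone synthesis (aminolysis of the ester by the magnesium amide, then Grignard addition to the chelated amide, which stops at the ketone); no stereocentre is involved.

**Step 6**
Reactants: 11 1-{2-[(3S,5S,6E)-5-methoxy-3-methylundec-6-en-1-yl]oxazol-4-yl}ethan-1-one
Product: 12 (2E)-N-methoxy-3-{2-[(3S,5S,6E)-5-methoxy-3-methylundec-6-en-1-yl]oxazol-4-yl}-N-methylbut-2-enamide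
Conditions: (EtO)2P(O)CH2C(O)N(OMe)Me, NaH, THF, 0 to 60 °C
Reagents that add atoms: diethyl [2-(methoxy(methyl)amino)-2-oxoethyl]phosphonate, CCOP(=O)(OCC)CC(=O)N(C)OC
Why: Horner–Wadsworth–Emmons olefination of the heteroaryl methyl ketone, expected to give the E-alkene (oxazolyl trans to the amide carbonyl) under thermodynamic control of the oxaphosphetane.

**Step 7**
Reactants: 12 (2E)-N-methoxy-3-{2-[(3S,5S,6E)-5-methoxy-3-methylundec-6-en-1-yl]oxazol-4-yl}-N-methylbut-2-enamide
Product: 13 (2E)-N-methoxy-3-{2-[(3S,5S)-5-methoxy-3-methyl-6-oxohexyl]oxazol-4-yl}-N-methylbut-2-enamide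
Conditions: OsO4 (2 mol%), NaIO4, 2,6-lutidine, dioxane/H2O, rt
Reagents that add atoms: sodium periodate, [Na+].[O-]I(=O)(=O)=O (oxygen delivered through catalytic OsO4, O=[Os](=O)(=O)=O)
Why: Lemieux–Johnson cleavage, which should take the electron-rich disubstituted alkene and leave the electron-poor, amide-conjugated trisubstituted alkene; the α-methoxy aldehyde is used without storage so that C12 is not epimerised.

**Step 8**
Reactants: 14 (E)-4-methoxybut-3-en-2-one
Product: 15 (E)-4-[(4-methoxybenzyl)oxy]but-3-en-2-one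
Conditions: 4-methoxybenzyl alcohol, PPTS (cat.), toluene, 60 °C, reduced pressure
Reagents that add atoms: 4-methoxybenzyl alcohol, COc1ccc(CO)cc1
Why: acid-catalysed vinylogous transesterification (addition–elimination at the β-carbon) driven by removal of methanol; the E-configured vinylogous ester is the thermodynamic product.

**Step 9**
Reactants: 15 (E)-4-[(4-methoxybenzyl)oxy]but-3-en-2-one
Product: 16 (2R,3E)-4-[(4-methoxybenzyl)oxy]but-3-en-2-ol
Conditions: (S)-2-methyl-CBS-oxazaborolidine (20 mol%), catecholborane, toluene, −78 °C; pH 7 buffer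
Reagents that add atoms: none
Why: Corey–Bakshi–Shibata reduction in which the alkenyl group acts as the large substituent, so the (S)-catalyst should deliver hydride to give the (R)-carbinol.

**Step 10**
Reactants: 16 (2R,3E)-4-[(4-methoxybenzyl)oxy]but-3-en-2-ol
Product: 17 (2R,3E)-4-[(4-methoxybenzyl)oxy]but-3-en-2-yl N,N-diisopropylcarbamate
Conditions: NaH, ClC(O)N(iPr)2, THF, 0 °C to rt
Reagents that add atoms: N,N-diisopropylcarbamoyl chloride, CC(C)N(C(C)C)C(Cl)=O
Why: O-carbamoylation of the sodium alkoxide under non-acidic conditions (the γ-alkoxy allylic alcohol is acid-labile); the stereocentre is retained.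

**Step 11**
Reactants: 13 (2E)-N-methoxy-3-{2-[(3S,5S)-5-methoxy-3-methyl-6-oxohexyl]oxazol-4-yl}-N-methylbut-2-enamide; 17 (2R,3E)-4-[(4-methoxybenzyl)oxy]but-3-en-2-yl N,N-diisopropylcarbamate
Product: 21 bromo-ketal carbamate (2-carbamoyloxy-2-methyl-3-bromo-4-PMBO-tetrahydrofuran carrying the C12 side arm), via lithiated carbamate 18 (not isolated), via allyltitanium reagent 19 (not isolated), via homoaldol titanium alkoxide 20 (not isolated)
Conditions: s-BuLi, TMEDA, Et2O, −78 °C; Ti(OiPr)4, −78 °C; 13, −78 °C; then NBS (1.5 equiv), THF, −78 to −40 °C; aq. NaHCO3/Na2S2O3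
Reagents that add atoms: N-bromosuccinimide, O=C1CCC(=O)N1Br
Why: Proposed new method: carbamate-directed deprotonation of 17 (retention) and Li-to-Ti exchange (inversion) should give the configurationally defined 1-oxyallyltitanium 19, which adds suprafacially through a Zimmerman–Traxler chair at its γ-carbon C14 to the aldehyde, forming C13–C14 and a (Z)-enol carbamate; NBS then brominates the enol carbamate at C15 and the titanium alkoxide oxygen captures the resulting C16 acyloxy-stabilised cation, forming ring O–C16. The closest known chemistry is the Hoppe homoaldol reaction of crotyl-type carbamates and the haloetherification of enol derivatives (glycal-type), which have not been shown for a γ-alkoxy carbamate or merged into one operation. The tetrahydrofuran closes by 5-exo-trig attack of the alkoxide on the C16=O(+) carbon (formally a 5-endo haloetherification made easy by the oxygen-stabilised cation). C14 is set by 1,3-chirality transfer from the carbamate carbon of 17 and C13 by the chair (E-γ-OPMB and the aldehyde residue both equatorial, giving 13,14-anti), so both are reagent-controlled and should override the Felkin bias of the α-methoxy aldehyde to give the 12,13-syn array; C15 is set by the C14 stereocentre (Br+ enters anti to the ring-forming C13 arm with the OPMB group in the alkene plane, giving Br trans to OPMB), and C16 is a ketal centre that is erased in step 12. The step needs γ- over α-attack of the allyl metal (titanium sits on the carbamate carbon), addition to CHO in preference to the Weinreb enamide (allyltitanium triisopropoxides are aldehyde-selective), and bromination of the enol carbamate rather than the electron-poor C6=C7 alkene or the anisyl ring (−78 °C).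

**Step 12**
Reactants: 21 bromo-ketal carbamate
Product: 22 (2E)-3-{2-[(3S,5S)-5-[(2R,3R,4S,5R)-5-allyl-4-bromo-3-(4-methoxybenzyloxy)-5-methyltetrahydrofuran-2-yl]-5-methoxy-3-methylpentyl]oxazol-4-yl}-N-methoxy-N-methylbut-2-enamide
Conditions: allyltrimethylsilane, BF3·OEt2, CH2Cl2, −78 to −40 °C
Reagents that add atoms: allyltrimethylsilane, C=CC[Si](C)(C)C
Why: Hosomi–Sakurai allylation of a cyclic oxocarbenium ion (C-glycosidation type): BF3 ionises the tertiary ketal carbamate and the allylsilane should add to C16 anti to the C15 bromine (bromonium-bridged cation) and syn to the C14 alkoxy group (inside-attack model), both of which give the quaternary centre with methyl cis to Br.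

**Step 13**
Reactants: 23 (R)-lactic acid
Product: 24 (2R,5R)-2-tert-butyl-5-methyl-1,3-dioxolan-4-one
Conditions: pivalaldehyde, p-TsOH (cat.), H2SO4 (cat.), pentane, reflux (Dean–Stark); crystallisation
Reagents that add atoms: pivalaldehyde, CC(C)(C)C=O
Why: Seebach acetalisation; the cis-dioxolanone is the thermodynamic product and is purified by crystallisation, the lactate stereocentre being untouched.

**Step 14**
Reactants: 24 (2R,5R)-2-tert-butyl-5-methyl-1,3-dioxolan-4-one
Product: 25 (2R,5S)-5-allyl-2-tert-butyl-5-methyl-1,3-dioxolan-4-one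
Conditions: LiN(iPr)2, THF, −78 °C; allyl bromide, −78 to −20 °C
Reagents that add atoms: allyl bromide, C=CCBr
Why: Seebach self-regeneration of stereocentres: the planar lithium enolate is allylated anti to the tert-butyl group of the acetal, which sets the quaternary C21.

**Step 15**
Reactants: 25 (2R,5S)-5-allyl-2-tert-butyl-5-methyl-1,3-dioxolan-4-one
Product: 26 2-(trimethylsilyl)ethyl (2S)-2-hydroxy-2-methylpent-4-enoate
Conditions: Me3SiCH2CH2OH, NaH (10 mol%), THF, 0 °C to rt
Reagents that add atoms: 2-(trimethylsilyl)ethanol, C[Si](C)(C)CCO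
Why: alkoxide-catalysed alcoholysis (transesterification) of the dioxolanone, which releases pivalaldehyde and leaves the quaternary stereocentre untouched.

**Step 16**
Reactants: 22 allyl bromotetrahydrofuran Weinreb enamide; 26 2-(trimethylsilyl)ethyl (2S)-2-hydroxy-2-methylpent-4-enoate
Product: 27 Z-alkene Weinreb enamide (22 with C16 carrying the (Z)-CH2CH=CHCH2C(CH3)(OH)CO2CH2CH2SiMe3 chain)
Conditions: 26 (4 equiv), Z-selective cyclometalated ruthenium nitrate catalyst [Ru(NO3)(=CH-C6H4-2-OiPr)(κ2-C,C-{1-(adamant-1-yl)-3-(2,6-iPr2C6H3)imidazolin-2-ylidene})] (5 mol%), THF, 35 °C, argon sparge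
Reagents that add atoms: none
Why: Z-selective olefin cross-metathesis; the cyclometalated catalyst forms the cis-disubstituted alkene kinetically, only the two terminal alkenes are reactive (the amide-conjugated trisubstituted alkene is inert), and excess 26 suppresses homodimerisation of 22.

**Step 17**
Reactants: 27 Z-alkene Weinreb enamide
Product: 28 enal (27 with CHO at C5 in place of the Weinreb amide)
Conditions: Cp2Zr(H)Cl, THF, rt, 20 min
Reagents that add atoms: none
Why: Schwartz-reagent reduction of a tertiary (Weinreb) amide to the aldehyde (Georg protocol): hydrozirconation of the amide carbonyl gives a zirconated hemiaminal that collapses to the enal on work-up, while the hindered ester, the bromide and the internal Z-alkene should react more slowly; no stereocentre is affected.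

**Step 18**
Reactants: 28 enal
Product: 29 Evans syn-aldol adduct (C5 OH, C4 Me, C3 acyl oxazolidinone)
Conditions: (R)-4-benzyl-3-propionyloxazolidin-2-one, Bu2BOTf, iPr2NEt, CH2Cl2, −78 to 0 °C; 28, −78 to −10 °C; pH 7 buffer, MeOH, H2O2
Reagents that add atoms: (R)-4-benzyl-3-propionyloxazolidin-2-one, CCC(=O)N1[C@H](Cc2ccccc2)COC1=O
Why: Evans syn-aldol reaction: the Z-dibutylboron enolate adds through a Zimmerman–Traxler chair to the enal, the (R)-auxiliary fixing C4 and C5 (2R,3S in the acyl chain, i.e. 4,5-syn in the sense of the target).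

**Step 19**
Reactants: 29 Evans syn-aldol adduct
Product: 30 C5 tert-butyldimethylsilyl ether of 29
Conditions: TBSOTf, 2,6-lutidine, CH2Cl2, −78 °C
Reagents that add atoms: tert-butyldimethylsilyl triflate, CC(C)(C)[Si](C)(C)OS(=O)(=O)C(F)(F)F
Why: silylation of the secondary allylic alcohol, much faster than that of the hindered tertiary C21 hydroxyl at −78 °C; no stereocentre is touched.

**Step 20**
Reactants: 30 C5 silyl ether
Product: 31 C14 alcohol (PMB removed)
Conditions: DDQ, CH2Cl2/pH 7 buffer, 0 °C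
Reagents that add atoms: none
Why: oxidative cleavage of the 4-methoxybenzyl ether by hydride abstraction and hydrolysis of the oxocarbenium ion; the silyl ether, esters, alkenes and bromide should be inert.

**Step 21**
Reactants: 31 C14 alcohol
Product: 32 C14 diethylphosphonoacetate
Conditions: (EtO)2P(O)CH2CO2H, EDC·HCl, DMAP (cat.), CH2Cl2, 0 °C to rt
Reagents that add atoms: diethylphosphonoacetic acid, CCOP(=O)(OCC)CC(=O)O
Why: Steglich esterification of the only free secondary hydroxyl (the tertiary C21 hydroxyl does not acylate under these conditions); C14 is retained.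

**Step 22**
Reactants: 32 C14 diethylphosphonoacetate
Product: 33 C3 primary alcohol (auxiliary removed)
Conditions: NaBH4, THF/H2O, 0 °C
Reagents that add atoms: none
Why: reductive removal of the Evans auxiliary with NaBH4; the imide carbonyl is far more electrophilic than the esters, and C4 is not epimerised.

**Step 23**
Reactants: 33 C3 primary alcohol
Product: 34 C3 aldehyde
Conditions: Dess–Martin periodinane, NaHCO3, CH2Cl2, 0 °C to rt
Reagents that add atoms: none
Why: Dess–Martin oxidation under buffered, non-epimerising conditions; the tertiary hydroxyl cannot be oxidised.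

**Step 24**
Reactants: 34 C3 aldehyde
Product: 35 macrolactone (C5 OTBS, C22 2-(trimethylsilyl)ethyl ester)
Conditions: LiCl, iPr2NEt, MeCN, rt, 1 mM (slow addition)
Reagents that add atoms: none
Why: intramolecular Horner–Wadsworth–Emmons macrocyclisation under Masamune–Roush conditions, which are mild enough to spare the α-stereocentre of the aldehyde and should give the E-enoate of the 18-membered ring.

**Step 25**
Reactants: 35 macrolactone
Product: 36 CNP0163177.2 (target)
Conditions: Bu4NF, THF, 0 °C to rt; aq. NH4Cl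
Reagents that add atoms: none
Why: fluoride-induced cleavage of the silyl ether and β-elimination of the 2-(trimethylsilyl)ethyl ester in one operation; the C15 bromide has no anti-periplanar hydrogen (H14 is cis, C16 is quaternary), so elimination is not expected.

**Compound list**

1 | (S)-citronellal, (3S)-3,7-dimethyloct-6-enal | O=CC[C@@H](C)CCC=C(C)C | starting material
2 | (6S,8S,9E)-2,6-dimethyltetradeca-2,9-dien-8-ol | O[C@H](/C=C/CCCC)C[C@@H](C)CCC=C(C)C | intermediate
3 | (6S,8S,9E)-8-methoxy-2,6-dimethyltetradeca-2,9-diene | CO[C@H](/C=C/CCCC)C[C@@H](C)CCC=C(C)C | intermediate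
4 | 3-[(3S,5S,6E)-5-methoxy-3-methylundec-6-en-1-yl]-2,2-dimethyloxirane (both epimers at the oxirane carbon) | CO[C@H](/C=C/CCCC)C[C@@H](C)CCC1OC1(C)C | intermediate
5 | (4S,6S,7E)-6-methoxy-4-methyldodec-7-enal | CO[C@H](/C=C/CCCC)C[C@@H](C)CCC=O | intermediate
6 | L-serine methyl ester hydrochloride | Cl.COC(=O)[C@@H](N)CO | starting material
7 | methyl (4S)-2-[(3S,5S,6E)-5-methoxy-3-methylundec-6-en-1-yl]oxazolidine-4-carboxylate (C2 epimers) | CO[C@H](/C=C/CCCC)C[C@@H](C)CCC1N[C@@H](CO1)C(=O)OC | intermediate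
8 | methyl (4S)-2-[(3S,5S,6E)-5-methoxy-3-methylundec-6-en-1-yl]-4,5-dihydrooxazole-4-carboxylate | CO[C@H](/C=C/CCCC)C[C@@H](C)CCC1=N[C@@H](CO1)C(=O)OC | intermediate
9 | methyl 2-[(3S,5S,6E)-5-methoxy-3-methylundec-6-en-1-yl]oxazole-4-carboxylate | CO[C@H](/C=C/CCCC)C[C@@H](C)CCc1nc(co1)C(=O)OC | intermediate
10 | N-methoxy-N-methyl-2-[(3S,5S,6E)-5-methoxy-3-methylundec-6-en-1-yl]oxazole-4-carboxamide | CO[C@H](/C=C/CCCC)C[C@@H](C)CCc1nc(co1)C(=O)N(C)OC | intermediate
11 | 1-{2-[(3S,5S,6E)-5-methoxy-3-methylundec-6-en-1-yl]oxazol-4-yl}ethan-1-one | CO[C@H](/C=C/CCCC)C[C@@H](C)CCc1nc(co1)C(C)=O | intermediate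
12 | (2E)-N-methoxy-3-{2-[(3S,5S,6E)-5-methoxy-3-methylundec-6-en-1-yl]oxazol-4-yl}-N-methylbut-2-enamide | CO[C@H](/C=C/CCCC)C[C@@H](C)CCc1nc(co1)/C(C)=C/C(=O)N(C)OC | intermediate
13 | (2E)-N-methoxy-3-{2-[(3S,5S)-5-methoxy-3-methyl-6-oxohexyl]oxazol-4-yl}-N-methylbut-2-enamide | CO[C@H](C=O)C[C@@H](C)CCc1nc(co1)/C(C)=C/C(=O)N(C)OC | intermediate
14 | (E)-4-methoxybut-3-en-2-one | CO/C=C/C(C)=O | starting material
15 | (E)-4-[(4-methoxybenzyl)oxy]but-3-en-2-one | COc1ccc(CO/C=C/C(C)=O)cc1 | intermediate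
16 | (2R,3E)-4-[(4-methoxybenzyl)oxy]but-3-en-2-ol | C[C@@H](O)/C=C/OCc1ccc(OC)cc1 | intermediate
17 | (2R,3E)-4-[(4-methoxybenzyl)oxy]but-3-en-2-yl N,N-diisopropylcarbamate | C[C@@H](OC(=O)N(C(C)C)C(C)C)/C=C/OCc1ccc(OC)cc1 | intermediate
18 | 2-lithio derivative of 17 (Li in place of H, retention) | C[C@@]([Li])(OC(=O)N(C(C)C)C(C)C)/C=C/OCc1ccc(OC)cc1 | intermediate
19 | 2-(triisopropoxytitanio) derivative of 17 (Ti on the opposite face to the former H) | C[C@]([Ti](OC(C)C)(OC(C)C)OC(C)C)(OC(=O)N(C(C)C)C(C)C)/C=C/OCc1ccc(OC)cc1 | intermediate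
20 | triisopropoxytitanium alkoxide of the homoaldol adduct: C13 O–Ti, C14 OPMB (13,14-anti; 12,13-syn), (Z)-enol carbamate C15=C16 | CO[C@H]([C@@H](O[Ti](OC(C)C)(OC(C)C)OC(C)C)[C@@H](OCc1ccc(OC)cc1)/C=C(/C)OC(=O)N(C(C)C)C(C)C)C[C@@H](C)CCc1nc(co1)/C(C)=C/C(=O)N(C)OC | intermediate
21 | bromo-ketal carbamate: tetrahydrofuran with C13 side arm, C14 OPMB, C15 Br (trans to OPMB), C16 methyl and N,N-diisopropylcarbamoyloxy (cis to Br) | COc1ccc(CO[C@@H]2[C@@H]([C@@H](OC)C[C@@H](C)CCc3nc(co3)/C(C)=C/C(=O)N(C)OC)O[C@@](C)(OC(=O)N(C(C)C)C(C)C)[C@H]2Br)cc1 | intermediate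
22 | (2E)-3-{2-[(3S,5S)-5-[(2R,3R,4S,5R)-5-allyl-4-bromo-3-(4-methoxybenzyloxy)-5-methyltetrahydrofuran-2-yl]-5-methoxy-3-methylpentyl]oxazol-4-yl}-N-methoxy-N-methylbut-2-enamide | COc1ccc(CO[C@@H]2[C@@H]([C@@H](OC)C[C@@H](C)CCc3nc(co3)/C(C)=C/C(=O)N(C)OC)O[C@](C)(CC=C)[C@H]2Br)cc1 | intermediate
23 | (R)-lactic acid | C[C@@H](O)C(=O)O | starting material
24 | (2R,5R)-2-tert-butyl-5-methyl-1,3-dioxolan-4-one | C[C@H]1O[C@@H](C(C)(C)C)OC1=O | intermediate
25 | (2R,5S)-5-allyl-2-tert-butyl-5-methyl-1,3-dioxolan-4-one | C=CC[C@]1(C)O[C@@H](C(C)(C)C)OC1=O | intermediate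
26 | 2-(trimethylsilyl)ethyl (2S)-2-hydroxy-2-methylpent-4-enoate | C=CC[C@](C)(O)C(=O)OCC[Si](C)(C)C | intermediate
27 | Weinreb enamide 22 in which C16 carries the (Z)-CH2CH=CHCH2C(CH3)(OH)CO2CH2CH2SiMe3 chain (C21 S; ring and chain stereocentres as in the target) | COc1ccc(CO[C@@H]2[C@@H]([C@@H](OC)C[C@@H](C)CCc3nc(co3)/C(C)=C/C(=O)N(C)OC)O[C@](C)(C/C=C\C[C@](C)(O)C(=O)OCC[Si](C)(C)C)[C@H]2Br)cc1 | intermediate
28 | enal: 27 with the Weinreb amide replaced by CHO (C5) | COc1ccc(CO[C@@H]2[C@@H]([C@@H](OC)C[C@@H](C)CCc3nc(co3)/C(C)=C/C=O)O[C@](C)(C/C=C\C[C@](C)(O)C(=O)OCC[Si](C)(C)C)[C@H]2Br)cc1 | intermediate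
29 | Evans syn-aldol adduct: C5 OH and C4 CH3 syn, C3 acyl on (R)-4-benzyloxazolidin-2-one (acyl chain 2R,3S) | COc1ccc(CO[C@@H]2[C@@H]([C@@H](OC)C[C@@H](C)CCc3nc(co3)/C(C)=C/[C@H](O)[C@@H](C)C(=O)N4[C@H](Cc5ccccc5)COC4=O)O[C@](C)(C/C=C\C[C@](C)(O)C(=O)OCC[Si](C)(C)C)[C@H]2Br)cc1 | intermediate
30 | C5 tert-butyldimethylsilyl ether of 29 | COc1ccc(CO[C@@H]2[C@@H]([C@@H](OC)C[C@@H](C)CCc3nc(co3)/C(C)=C/[C@H](O[Si](C)(C)C(C)(C)C)[C@@H](C)C(=O)N4[C@H](Cc5ccccc5)COC4=O)O[C@](C)(C/C=C\C[C@](C)(O)C(=O)OCC[Si](C)(C)C)[C@H]2Br)cc1 | intermediate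
31 | C14 alcohol: 30 without the 4-methoxybenzyl group | O[C@@H]1[C@@H]([C@@H](OC)C[C@@H](C)CCc2nc(co2)/C(C)=C/[C@H](O[Si](C)(C)C(C)(C)C)[C@@H](C)C(=O)N3[C@H](Cc4ccccc4)COC3=O)O[C@](C)(C/C=C\C[C@](C)(O)C(=O)OCC[Si](C)(C)C)[C@H]1Br | intermediate
32 | C14 diethylphosphonoacetate of 31 | CCOP(=O)(OCC)CC(=O)O[C@@H]1[C@@H]([C@@H](OC)C[C@@H](C)CCc2nc(co2)/C(C)=C/[C@H](O[Si](C)(C)C(C)(C)C)[C@@H](C)C(=O)N3[C@H](Cc4ccccc4)COC3=O)O[C@](C)(C/C=C\C[C@](C)(O)C(=O)OCC[Si](C)(C)C)[C@H]1Br | intermediate
33 | C3 primary alcohol: 32 with CH2OH in place of the acyl oxazolidinone | CCOP(=O)(OCC)CC(=O)O[C@@H]1[C@@H]([C@@H](OC)C[C@@H](C)CCc2nc(co2)/C(C)=C/[C@H](O[Si](C)(C)C(C)(C)C)[C@@H](C)CO)O[C@](C)(C/C=C\C[C@](C)(O)C(=O)OCC[Si](C)(C)C)[C@H]1Br | intermediate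
34 | C3 aldehyde derived from 33 | CCOP(=O)(OCC)CC(=O)O[C@@H]1[C@@H]([C@@H](OC)C[C@@H](C)CCc2nc(co2)/C(C)=C/[C@H](O[Si](C)(C)C(C)(C)C)[C@@H](C)C=O)O[C@](C)(C/C=C\C[C@](C)(O)C(=O)OCC[Si](C)(C)C)[C@H]1Br | intermediate
35 | macrolactone with C5 OTBS and C22 2-(trimethylsilyl)ethyl ester (2E,6E,18Z; stereocentres as in the target) | CO[C@H]1C[C@@H](C)CCc2nc(co2)/C(C)=C/[C@H](O[Si](C)(C)C(C)(C)C)[C@@H](C)/C=C/C(=O)O[C@@H]2[C@@H]1O[C@](C)(C/C=C\C[C@](C)(O)C(=O)OCC[Si](C)(C)C)[C@H]2Br | intermediate
36 | CNP0163177.2: (2E,4S,5R,6E,10S,12S,13R,14R,15S,16R,18Z,21S) 18-membered oxazole macrolide with the bromotetrahydrofuran and the α-hydroxy-α-methyl acid side chain | CO[C@H]1C[C@@H](C)CCc2nc(co2)/C(C)=C/[C@H](O)[C@@H](C)/C=C/C(=O)O[C@@H]2[C@@H]1O[C@](C)(C/C=C\C[C@](C)(O)C(=O)O)[C@H]2Br | target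

**Step count and risks**

Total: 25 steps. Longest linear sequence: 19 steps (steps 1–7, 11, 12, 16–25).

Steps most likely to fail:

First, step 11 (Proposed new method). What may go wrong: competing vinylic lithiation or loss of configuration of the lithiated γ-alkoxy carbamate, erosion of reagent control against the Felkin bias of the α-methoxy aldehyde (wrong C13/C14 pair), or consumption of the bromine source by the amine or the anisyl ring instead of the enol carbamate. The fallback uses known reactions only, sets out from 13 and returns at 22.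
- Chelation-controlled addition of vinylmagnesium bromide to 13 (MgBr2·OEt2, CH2Cl2, −78 °C) would give the 12,13-syn vinyl carbinol F1.
- TBSOTf/2,6-lutidine would give its silyl ether F2, and OsO4/NaIO4 cleavage of the vinyl group the α-silyloxy aldehyde F3.
- Negishi carboalumination of pent-1-en-4-yne (Me3Al, cat. Cp2ZrCl2) gives the (E)-alkenylalane F4 and, with I2, (E)-1-iodo-2-methylpenta-1,4-diene F5.
- Nozaki–Hiyama–Kishi coupling of F5 with F3 (CrCl2, cat. NiCl2, DMSO) should give the Felkin (13,14-anti) allylic alcohol F6, with the E-trisubstituted C15=C16 alkene already in place.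
- 4-Methoxybenzyl trichloroacetimidate with cat. La(OTf)3 would give the PMB ether F7, and Bu4NF the C13 alcohol F8.
- NBS (CH2Cl2, −40 °C) then closes the ring by 5-endo bromoetherification with anti-addition of O and Br across the E-alkene, which gives 22.

In this detour the two ring bonds are made in separate steps, and because C16 is set by stereospecific anti-addition it also removes the dependence on the facial selectivity of step 12.

Second, step 16. What may go wrong: low Z-selectivity, homodimerisation, or deactivation of the catalyst by the Lewis-basic oxazole and Weinreb amide. The fallback replaces metathesis by a Z-selective Wittig reaction, sets out from 22 and 25 and returns at 27.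
- OsO4/NaIO4 on 22 (terminal alkene in preference to the electron-poor enamide) would give the C18 aldehyde F9.
- Ozonolysis of 25 with NaBH4 work-up at low temperature would give the hydroxyethyl dioxolanone F10; I2/PPh3/imidazole the iodide F11; PPh3 in hot MeCN the phosphonium iodide F12.
- The ylide from F12 (NaN(SiMe3)2, THF, −78 °C) and F9 should give the Z-alkene dioxolanone F13.
- Alcoholysis of F13 under the conditions of step 15 gives 27.

Third, step 17. What may go wrong: hydrozirconation of the Z-alkene or over-reduction alongside the amide reduction. The fallback changes the order of events so that an ordinary hydride reduction is run before any ester is present; it sets out from 22 and returns at 28. iBu2AlH (CH2Cl2, −78 °C) would reduce the Weinreb enamide of 22 to the enal F14, and Z-selective cross-metathesis of F14 with 26 under the conditions of step 16 would then give 28.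

**Further compounds**

F1 | step 11 | vinyl carbinol: 13 after addition of vinyl to C13 (12,13-syn) | CO[C@H]([C@@H](O)C=C)C[C@@H](C)CCc1nc(co1)/C(C)=C/C(=O)N(C)OC
F2 | step 11 | tert-butyldimethylsilyl ether of F1 | CO[C@H]([C@@H](O[Si](C)(C)C(C)(C)C)C=C)C[C@@H](C)CCc1nc(co1)/C(C)=C/C(=O)N(C)OC
F3 | step 11 | α-silyloxy aldehyde (C14 aldehyde) | CO[C@H]([C@@H](O[Si](C)(C)C(C)(C)C)C=O)C[C@@H](C)CCc1nc(co1)/C(C)=C/C(=O)N(C)OC
F4 | step 11 | dimethyl[(E)-2-methylpenta-1,4-dien-1-yl]alane | C[Al](C)/C=C(\C)CC=C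
F5 | step 11 | (E)-1-iodo-2-methylpenta-1,4-diene | I/C=C(\C)CC=C
F6 | step 11 | allylic alcohol: C13 OTBS, C14 OH (13,14-anti), E-C15=C16(CH3)CH2CH=CH2 | CO[C@H]([C@@H](O[Si](C)(C)C(C)(C)C)[C@@H](O)/C=C(\C)CC=C)C[C@@H](C)CCc1nc(co1)/C(C)=C/C(=O)N(C)OC
F7 | step 11 | C14 4-methoxybenzyl ether of F6 | CO[C@H]([C@@H](O[Si](C)(C)C(C)(C)C)[C@@H](OCc2ccc(OC)cc2)/C=C(\C)CC=C)C[C@@H](C)CCc1nc(co1)/C(C)=C/C(=O)N(C)OC
F8 | step 11 | C13 alcohol: F7 without the silyl group | CO[C@H]([C@@H](O)[C@@H](OCc2ccc(OC)cc2)/C=C(\C)CC=C)C[C@@H](C)CCc1nc(co1)/C(C)=C/C(=O)N(C)OC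
F9 | step 16 | C18 aldehyde: 22 with CH2CHO on C16 | COc1ccc(CO[C@@H]2[C@@H]([C@@H](OC)C[C@@H](C)CCc3nc(co3)/C(C)=C/C(=O)N(C)OC)O[C@](C)(CC=O)[C@H]2Br)cc1
F10 | step 16 | (2R,5S)-2-tert-butyl-5-(2-hydroxyethyl)-5-methyl-1,3-dioxolan-4-one | OCC[C@]1(C)O[C@@H](C(C)(C)C)OC1=O
F11 | step 16 | (2R,5S)-2-tert-butyl-5-(2-iodoethyl)-5-methyl-1,3-dioxolan-4-one | ICC[C@]1(C)O[C@@H](C(C)(C)C)OC1=O
F12 | step 16 | {2-[(2R,4S)-2-tert-butyl-4-methyl-5-oxo-1,3-dioxolan-4-yl]ethyl}triphenylphosphonium iodide | c1ccccc1[P+](c1ccccc1)(c1ccccc1)CC[C@]1(C)O[C@@H](C(C)(C)C)OC1=O.[I-]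
F13 | step 16 | Z-alkene dioxolanone: 27 with the hydroxy ester masked as the tert-butyl dioxolanone | COc1ccc(CO[C@@H]2[C@@H]([C@@H](OC)C[C@@H](C)CCc3nc(co3)/C(C)=C/C(=O)N(C)OC)O[C@](C)(C/C=C\C[C@]3(C)O[C@@H](C(C)(C)C)OC3=O)[C@H]2Br)cc1
F14 | step 17 | enal: 22 with CHO in place of the Weinreb amide | COc1ccc(CO[C@@H]2[C@@H]([C@@H](OC)C[C@@H](C)CCc3nc(co3)/C(C)=C/C=O)O[C@](C)(CC=C)[C@H]2Br)cc1
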